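**Two flasks.** Temperature separates epsilon, at 15 °C, from delta, at 35 °C; each is read at 12 h.

| flask | free monomer | pre-initiator | temperature | remark | time |
|---|---|---|---|---|---|
| north-west | 0.14 M | 1.2 mol% | 20 °C | run made earlier |  |
| north | 0.14 M | 5 mol% | 31 °C | run made earlier |  |
| east | 0.28 M | 2.5 mol% | 20 °C | run made earlier |  |
| epsilon | 0.14 M | 2.5 mol% | 15 °C |  | 12 h |
| delta | 0.14 M | 2.5 mol% | 35 °C |  | 12 h |

- north-west (time / h: monomer in chains / %, free monomer / %): 1.00: 2, 94; 2.50: 0, 80; 6.00: 2, 55; 15.0: 8, 23
- north (time / h: monomer in chains / %, free monomer / %): 0.417: 1, 87; 1.00: 5, 65; 2.50: 9, 35; 6.00: 28, 6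
- east (time / h: monomer in chains / %, free monomer / %): 2.00: 0, 85; 5.00: 13, 54; 10.0: 17, 30; 15.0: 26, 16

(standard deviation of a reading: 2 percentage points)

- the flask that comes out highest in amount of monomer in chains, in percent of the free monomer charged, or "all alike" when all lie within 1.5 percentage points (epsilon / delta / all alike)
- monomer in chains at the end, in percent of the free monomer charged, epsilon
- monomer in chains at the end, in percent of the free monomer charged, delta



**Missing monomer.** At the last reading of the north run, 6 % is free and 28 % is in chains, so the rest is missing. Between readings the missing part is replaced by its mean over the run, 48.8 % of the charge. Chains divided by that mean and by the time give 0.0956 /h, the clearing constant: the hourly gain in chains per unit of missing monomer, a pseudo-first-order constant read from the scattered north run.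

**Two extremes.** Delta is charged with half the north run's pre-initiator concentration, so this reckoning scales the constant to 0.0478 /h. If free monomer left evenly over the run, the missing mean would be half the charge, giving 28.7 % in chains. If it left at once, chains would reach 43.7 %. The north run's free monomer, read as first-order, has a half-life of 1.48 h, shorter than delta's time, so this reckoning places delta above the slow extreme. This reckoning takes the midpoint, 36.2 %, without counting delta's extra warmth. Epsilon is colder than the east run, whose chains, scaled by concentration and time, give this reckoning 10.4 % before any allowance for cold, less than delta's lower extreme, so this reckoning names delta.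

**Forecast.** It names delta, with 7 % for epsilon and 36 % for delta, on this ground: “The free monomer falls first-order, but chains lag far behind it”.

**Result.** Epsilon gives 6.68 % and delta 34.7 %, so delta stands higher. Delta's value lies between the extremes, 28.7 % and 43.7 %.

    free monomer ⇌ dormant form (K = 4.30, k = 0.610 /h, Ea = 98.0 kJ/mol, ΔH = −81.0 kJ/mol)
    free monomer + living end → monomer in chains + living end, rate k2*[living end]*[free monomer] (k = 74.0 /M/h, Ea = 51.0 kJ/mol)
    pre-initiator ⇌ initiator (K = 0.920, k = 0.310 /h, Ea = 97.0 kJ/mol, ΔH = −15.0 kJ/mol)
    free monomer + initiator → living end + monomer in chains (k = 100 /M/h, Ea = 54.0 kJ/mol)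
    (constants at 35 °C)

In epsilon at 5.08 h, free monomer's half-life by the forward step into dormant form alone is 16 h, shorter than the 110 h by the step into chains. In delta at the end, the missing monomer stands as this dormant form, 55.6 %.

**Second flask.** Kept at 0 °C, the neighbour of epsilon has 94 % free monomer left. The clearing constant, read at 31 °C and scaled to this flask's pre-initiator concentration as for delta, with half the missing part as its mean, gives 1.62 % with no allowance for cold. The computed flask holds 0.345 %, lower.

(The data were computed with constants of no real substance, noise included.)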